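## Structural features

The target (15) is a depside: two benzene rings joined only by an ester, with the carbonyl carbon on ring A C1 and the ester oxygen on ring B C4. Ring A, numbered from the acyl-bearing carbon, carries OH at C2, CH3 at C3, OCH3 at C4, Cl at C5 and CH3 at C6. Ring B, numbered from the carbon bearing the methoxycarbonyl group, carries OH at C2 and CH3 at C3, C5 and C6, so both rings are hexasubstituted. There is no stereogenic centre, hence no adjacent stereocentres; the problem is one of regiochemistry and crowding. The fragile elements are the aryl ester (an activated acyl donor toward hydroxide or alkoxide), the methyl ester, the two hydrogen-bonded phenols (oxidisable, and nucleophilic once deprotonated) and the aryl chloride, which forbids forcing hydrogenolysis. The real difficulty is the central ester: its carbonyl carbon lies between the C2 oxygen and the C6 methyl of ring A, and its oxygen lies between the C3 and C5 methyls of ring B, so addition–elimination at that carbonyl has four ortho substituents around the reacting centres. A second difficulty is telling apart four phenolic oxygens, of which one is a methyl ether, one is acylated and two are free. The key step uses ring B C4, which is para to the C1 ester, has no ortho hydrogen, and is the only unsubstituted carbon of a simple ring B precursor. It can be iodinated, raised to a diaryl-λ3-iodane and bonded to the ring A carboxylate oxygen, which moves bond formation from the shielded carbonyl carbon to the ring carbon.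

## Logic of the disconnections

From 15 back to 13: the two hydroxyls next to carbonyl groups are capped as methyl ethers; in the forward sense two O–CH3 bonds are cleaved through 14. Free phenols would be oxidised in the iodine chemistry of ring B and would compete as nucleophiles in the coupling. Methyl is retained on purpose: it is the one ether that survives electrophilic iodination, peracid with sulfonic acid, and a hot carboxylate, whereas benzyl, allyl, acetal or silyl ethers would each fail at one of these stages. The skeleton is not simplified; the gain is that the oxygens are differentiated by position alone. The forward step must remove only the two methyl groups that can be held in a chelate with a carbonyl oxygen, and spare the ring A C4 methoxyl and both esters.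

From 13 back to 11 and 7: the bond between ring B C4 and the ester oxygen is cut. Cutting there keeps the di-ortho-substituted acyl carbon of ring A as an intact carboxylate, so the union needs no attack at that carbon. The molecule falls into two halves of similar size, each a hexasubstituted benzene made by simple aromatic substitutions, and the route becomes convergent. The substitution patterns of 7, 11 and 13 follow atom for atom from 15 and need no adjustment. The forward step (through 12) must transfer the ring B aryl group, not the spectator aryl group, from iodine to oxygen.

From 7 back to 4 and 5: the bond between iodine and the trimethoxyphenyl ring is cut. An unsymmetrical salt with an electron-rich, non-transferable partner avoids wasting a second ring B unit. This leaves a plain aryl iodide and a commercial arene. The forward step (through 6) must oxidise iodine in preference to the electron-rich ring and attach a bulky arene to an iodine flanked by two methyl groups.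

From 4 back to 3: the C4–I bond is cut. C4 is the only ring carbon of 3 that bears hydrogen, so no regiochemical choice arises. The forward step needs an electrophile strong enough for a position para to an ester and between two methyl groups.

From 3 back to 2: the two O–CH3 bonds of the ester and the C2 ether are cut, so both come from one alkylation. The forward step must fully alkylate a hydrogen-bonded, flanked hydroxyl.

From 2 back to 1: the bond between ring B C1 and the carboxyl carbon is cut. The hydroxyl of 1 directs carboxylation to its only free ortho carbon, and 1 already carries the three methyl groups in the right places. The forward step must carboxylate next to a methyl group.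

From 11 back to 10: the acid is traced to its methyl ester (forward: cleavage of the acyl–OCH3 bond), because the commercial source of ring A is a methyl ester. The forward step must hydrolyse a doubly ortho-substituted ester without touching the aryl ethers or the chloride.

From 10 back to 9: the two aryl O–CH3 bonds are cut. One alkylation installs the permanent C4 methoxyl and the temporary C2 cap together. Both hydroxyls must react completely.

From 9 back to 8: the C5–Cl bond is cut. C5 is the only free ring position of 8 and is activated by both hydroxyls. The forward step must stop at monochlorination and avoid ipso attack on the substituted carbons.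

## Other disconnections considered

Alternative 1: The cut removes ring B bonds C1–C6 and C3–C4 and takes ring B back to two acyclic esters, methyl 3-oxopentanoate A1 and methyl tiglate A2. In the forward key step an alkoxide base would add the doubly activated carbon of A1 to the β-carbon of A2. The ethyl ketone enolate would then close onto the ester carbonyl of A2 to give methyl 3,5,6-trimethyl-2,4-dioxocyclohexane-1-carboxylate A3 as a diastereomer mixture. Dehydrogenation would give methyl 2,4-dihydroxy-3,5,6-trimethylbenzoate A4.
- In its favour: both partners are cheap, and A4 would be reached in two operations against four for 7. The C2 hydroxyl of A4 is deactivated by chelation and needs no protection, so the final deprotection would concern one methoxyl, not two. On step count (about seven in total) and protecting-group economy it is better than the chosen plan.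
- Against it: A2 is an α,β-disubstituted, sluggish acceptor that invites self-condensation of A1. Aromatising a ring with methyl groups on both sp3 carbons risks halogenation elsewhere. Above all, the inter-ring bond would again be made by acylating the flanked C4 hydroxyl of A4 with the di-ortho-substituted acid 11, through a crowded tetrahedral intermediate or an acylium ion.
- Comparison: the chosen plan forms the same ester at the aryl carbon by ligand coupling, so its decisive step does not depend on access to the acyl carbon. On regiochemical certainty of ring B the two are equal. Alternative 1 carries its main risk in the step that joins the halves.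

Alternative 2: The cut removes ring B bonds C5–C6, C2–C3, C4–C5 and C1–C2 and builds ring B from methyl (E)-5-diazo-3-methyl-4-oxohex-2-enoate A5 and 1-(triisopropylsiloxy)propyne A6. The forward key step would be a photochemical Wolff rearrangement of A5, ketene–alkyne [2+2] cycloaddition with A6, four-electron electrocyclic opening, six-electron electrocyclic closure and tautomerisation. The product would be methyl 2-hydroxy-3,5,6-trimethyl-4-(triisopropylsilyloxy)benzoate A7.
- In its favour: every substituent of ring B is fixed by the connectivity of two acyclic partners. The C4 oxygen emerges as a silyl ether while the C2 hydroxyl is free, so the two oxygens are orthogonally differentiated in one step. On that point it is better than the chosen plan, which must remove a methyl ether from ring B at the end.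
- Against it: A5 needs a multistep synthesis ending in a diazo transfer, A6 needs ynolate chemistry, and the cascade is photochemical with a sensitive, electron-poor diazo ketone. Desilylation of A7 only leads to A4, so the hindered O-acylation with 11 remains to be solved.
- Comparison: regiochemical certainty is equal, since every aromatic substitution in the chosen plan occurs at the only free position. Alternative 2 would need clearly more steps (about twelve or more) and still ends at acylation of a crowded carbonyl, where the chosen plan uses carboxylate arylation.

Alternative 3: The cut removes ring A bonds C1–C2 and C5–C6. Ring A would be built on a preformed ester by thermal [4+2] cycloaddition of 1,3-dimethoxy-2-methyl-1-(trimethylsilyloxy)buta-1,3-diene A8 to methyl 4-(but-2-ynoyloxy)-2-(methoxymethoxy)-3,5,6-trimethylbenzoate A9. 1,4-Elimination of the acetal alkoxy group would aromatise the adduct to the deschloro depside methyl 4-[(2-hydroxy-4-methoxy-3,6-dimethylbenzoyl)oxy]-2-(methoxymethoxy)-3,5,6-trimethylbenzoate A10. Chlorination at ring A C5 and acidic removal of the acetal would finish.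
- In its favour: the ester linkage is set while the acyl partner is a slim alkynoyl group, so no addition to a di-ortho-substituted benzoyl carbon is needed. On this it equals the chosen plan. Ring A would arrive with its C2 hydroxyl free and its C4 methoxyl in place, which is better than the chosen plan on ring A deprotection. The late chlorination has only one ring position open.
- Against it: a but-2-ynoate with a β-methyl group is a poor dienophile. A8 is hindered and hydrolytically labile at the temperature such a dienophile needs. A9 needs a ring B diol protected only at the chelated, less reactive C2 hydroxyl, which runs against the intrinsic reactivity order seen in A4 and costs protect and deprotect steps.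
- Comparison: the polarity-controlled regiochemistry of the cycloaddition matches the positional certainty of the chosen plan. Alternative 3 would be longer (about ten to eleven steps) and carries its main risk in a thermally demanding cycloaddition, where the chosen plan uses a ligand coupling with a built-in leaving group.

Key step: step 8

Remark on the chemistry: phenoxide and carboxylate salts that differ from a numbered compound only by exchange of a proton for an alkali metal are treated as forms of that compound and are not numbered separately.

## Route

Step 1
Reactants: 1 2,4,5-trimethylphenol
Product: 2 2-hydroxy-3,5,6-trimethylbenzoic acid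
Conditions: NaOH (1 equiv), H2O; toluene, azeotropic drying; CO2 (50 bar), 150 °C; then aq. HCl
Reagents that add atoms: carbon dioxide, O=C=O
Why: Kolbe–Schmitt carboxylation of the dry sodium salt of 1 through a sodium-chelated transition state; the para carbon carries a methyl group and only one ortho carbon is free, so the carboxyl can only enter between the hydroxyl and the neighbouring methyl, and the hindered salicylate should be stabilised by its internal hydrogen bond.

Step 2
Reactants: 2 2-hydroxy-3,5,6-trimethylbenzoic acid
Product: 3 methyl 2-methoxy-3,5,6-trimethylbenzoate
Conditions: MeI (3 equiv), K2CO3, DMF, 40 °C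
Reagents that add atoms: iodomethane, CI
Why: Carboxylate O-alkylation and Williamson etherification by SN2 attack on iodomethane; neither reaction involves the crowded carbonyl carbon, and excess reagent with mild heating should overcome the hydrogen bond that holds the C2 hydroxyl.

Step 3
Reactants: 3 methyl 2-methoxy-3,5,6-trimethylbenzoate
Product: 4 methyl 4-iodo-2-methoxy-3,5,6-trimethylbenzoate
Conditions: NIS (1.2 equiv), CF3CO2H, TfOH (cat.), CH2Cl2, 0 °C to rt
Reagents that add atoms: N-iodosuccinimide, O=C1CCC(=O)N1I
Why: Electrophilic aromatic iodination by acid-activated N-iodosuccinimide; C4 is the only ring carbon bearing hydrogen, it is activated by the two flanking methyl groups, and the ester, twisted out of the ring plane by its two ortho neighbours, deactivates it mainly by induction.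

Step 4
Reactants: 4 methyl 4-iodo-2-methoxy-3,5,6-trimethylbenzoate; 5 1,3,5-trimethoxybenzene
Product: 7 [3-methoxy-4-(methoxycarbonyl)-2,5,6-trimethylphenyl](2,4,6-trimethoxyphenyl)iodonium tosylate, via hydroxy(tosyloxy)iodoarene 6 (not isolated)
Conditions: mCPBA (1.05 equiv), TsOH·H2O (1.0 equiv), MeCN, 77 °C; then 5 (1.0 equiv), 77 °C to rt; Et2O trituration
Reagents that add atoms: p-toluenesulfonic acid monohydrate, Cc1ccc(cc1)S(=O)(=O)O.O
Why: The peracid oxidises the aryl iodide in the presence of the sulfonic acid to the hydroxy(tosyloxy)-λ3-iodane 6, whose electrophilic trivalent iodine is attacked by the very electron-rich 5 (electrophilic aromatic substitution at iodine, known one-pot synthesis of aryl(trimethoxyphenyl)iodonium tosylates); iodine should be oxidised faster than the fully substituted ring, and the attachment of iodine at ring B C4 is carried over from 4.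

Step 5
Reactants: 8 methyl 2,4-dihydroxy-3,6-dimethylbenzoate (atraric acid)
Product: 9 methyl 5-chloro-2,4-dihydroxy-3,6-dimethylbenzoate
Conditions: SO2Cl2 (1.05 equiv), Et2O, 0 °C to rt
Reagents that add atoms: sulfuryl chloride, O=S(=O)(Cl)Cl
Why: Electrophilic aromatic chlorination; C5 is the only unsubstituted ring carbon of 8 and lies ortho to the C4 hydroxyl and para to the C2 hydroxyl, so one equivalent at low temperature should stop at the monochloride.

Step 6
Reactants: 9 methyl 5-chloro-2,4-dihydroxy-3,6-dimethylbenzoate
Product: 10 methyl 5-chloro-2,4-dimethoxy-3,6-dimethylbenzoate
Conditions: MeI (4 equiv), K2CO3, DMF, 50 °C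
Reagents that add atoms: iodomethane, CI
Why: Twofold Williamson etherification; the acidic C4 hydroxyl should react first and the chelated C2 hydroxyl follow with excess iodomethane in a dipolar aprotic solvent, while carbonate leaves the methyl ester alone.

Step 7
Reactants: 10 methyl 5-chloro-2,4-dimethoxy-3,6-dimethylbenzoate
Product: 11 5-chloro-2,4-dimethoxy-3,6-dimethylbenzoic acid
Conditions: KOH, DMSO/H2O (4:1), 100 °C; then aq. HCl, 0 °C
Reagents that add atoms: potassium hydroxide, [K+].[OH-]
Why: Saponification by acyl substitution (BAc2); the carbonyl is shielded by the C2 methoxyl and the C6 methyl, so poorly solvated hydroxide in aqueous DMSO and heat are used, the chloride on this electron-rich ring is inert to hydroxide, and cold acidification should avoid decarboxylation.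

Step 8
Reactants: 11 5-chloro-2,4-dimethoxy-3,6-dimethylbenzoic acid; 7 [3-methoxy-4-(methoxycarbonyl)-2,5,6-trimethylphenyl](2,4,6-trimethoxyphenyl)iodonium tosylate
Product: 13 methyl 4-[(5-chloro-2,4-dimethoxy-3,6-dimethylbenzoyl)oxy]-2-methoxy-3,5,6-trimethylbenzoate, via iodonium carboxylate 12 (not isolated)
Conditions: KOtBu (1.05 equiv), toluene, rt; then 7 (1.1 equiv), 110 °C
Reagents that add atoms: none
Why: KOtBu converts 11 into its potassium salt, which exchanges with the tosylate of 7 to give the iodonium carboxylate 12, a T-shaped λ3-iodane with an I–O bond. On heating, ligand coupling (reductive elimination from trivalent iodine through a three-centre transition state at the ipso carbon) should join the carboxylate oxygen to ring B C4 and release 2-iodo-1,3,5-trimethoxybenzene. The closest known reaction type is the metal-free O-arylation of carboxylic acids with diaryliodonium salts that carry a trimethoxyphenyl spectator group. No ring is closed and no stereocentre is formed. The step needs chemoselective transfer of the ring B aryl group: the trimethoxyphenyl ring, with donors ortho and para to iodine, resists attack at its ipso carbon, whereas ring B C4 is para to the ester and its two ortho methyls favour the transferring position on iodine. Positional integrity is secured because both carbons ortho to iodine carry methyl groups, so no aryne can form and oxygen can only arrive at C4. The shielded acyl carbon of ring A is never attacked, so its two ortho substituents do not hinder the bond formation. The base is consumed by 11 before 7 is added, which keeps alkoxide away from the methyl ester and from the iodonium salt.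

Step 9
Reactants: 13 methyl 4-[(5-chloro-2,4-dimethoxy-3,6-dimethylbenzoyl)oxy]-2-methoxy-3,5,6-trimethylbenzoate
Product: 15 methyl 4-[(5-chloro-2-hydroxy-4-methoxy-3,6-dimethylbenzoyl)oxy]-2-hydroxy-3,5,6-trimethylbenzoate (target), via bis(dichloroboryl) ether 14 (not isolated)
Conditions: BCl3 (3 equiv, 1 M in CH2Cl2), CH2Cl2, −78 to 0 °C; then ice-water
Reagents that add atoms: none
Why: Chelation-controlled ether cleavage: BCl3 binds each carbonyl oxygen together with the adjacent methoxyl oxygen in a six-membered chelate, chloride removes the methyl group by SN2 attack to give the aryloxydichloroborane 14, and water liberates the two hydrogen-bonded phenols; the ring A C4 methoxyl has no carbonyl neighbour and should not be activated at low temperature, and the esters and the aryl chloride should be untouched under these conditions.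

## Compound list

1 | 2,4,5-trimethylphenol | Cc1cc(C)c(O)cc1C | starting material
2 | 2-hydroxy-3,5,6-trimethylbenzoic acid | OC(=O)c1c(C)c(C)cc(C)c1O | intermediate
3 | methyl 2-methoxy-3,5,6-trimethylbenzoate | COC(=O)c1c(C)c(C)cc(C)c1OC | intermediate
4 | methyl 4-iodo-2-methoxy-3,5,6-trimethylbenzoate | COC(=O)c1c(C)c(C)c(I)c(C)c1OC | intermediate
5 | 1,3,5-trimethoxybenzene | COc1cc(OC)cc(OC)c1 | starting material
6 | methyl 4-[hydroxy(tosyloxy)-λ3-iodanyl]-2-methoxy-3,5,6-trimethylbenzoate | COC(=O)c1c(C)c(C)c(I(O)OS(=O)(=O)c2ccc(C)cc2)c(C)c1OC | intermediate
7 | [3-methoxy-4-(methoxycarbonyl)-2,5,6-trimethylphenyl](2,4,6-trimethoxyphenyl)iodonium tosylate | COC(=O)c1c(C)c(C)c([I+]c2c(OC)cc(OC)cc2OC)c(C)c1OC.Cc1ccc(cc1)S(=O)(=O)[O-] | intermediate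
8 | methyl 2,4-dihydroxy-3,6-dimethylbenzoate (atraric acid) | COC(=O)c1c(C)cc(O)c(C)c1O | starting material
9 | methyl 5-chloro-2,4-dihydroxy-3,6-dimethylbenzoate | COC(=O)c1c(C)c(Cl)c(O)c(C)c1O | intermediate
10 | methyl 5-chloro-2,4-dimethoxy-3,6-dimethylbenzoate | COC(=O)c1c(C)c(Cl)c(OC)c(C)c1OC | intermediate
11 | 5-chloro-2,4-dimethoxy-3,6-dimethylbenzoic acid | COc1c(C)c(OC)c(Cl)c(C)c1C(=O)O | intermediate
12 | [3-methoxy-4-(methoxycarbonyl)-2,5,6-trimethylphenyl](2,4,6-trimethoxyphenyl)iodonium 5-chloro-2,4-dimethoxy-3,6-dimethylbenzoate | COC(=O)c1c(C)c(C)c([I+]c2c(OC)cc(OC)cc2OC)c(C)c1OC.COc1c(C)c(OC)c(Cl)c(C)c1C(=O)[O-] | intermediate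
13 | methyl 4-[(5-chloro-2,4-dimethoxy-3,6-dimethylbenzoyl)oxy]-2-methoxy-3,5,6-trimethylbenzoate | COC(=O)c1c(C)c(C)c(OC(=O)c2c(C)c(Cl)c(OC)c(C)c2OC)c(C)c1OC | intermediate
14 | methyl 4-({5-chloro-2-[(dichloroboranyl)oxy]-4-methoxy-3,6-dimethylbenzoyl}oxy)-2-[(dichloroboranyl)oxy]-3,5,6-trimethylbenzoate | COC(=O)c1c(C)c(C)c(OC(=O)c2c(C)c(Cl)c(OC)c(C)c2OB(Cl)Cl)c(C)c1OB(Cl)Cl | intermediate
15 | methyl 4-[(5-chloro-2-hydroxy-4-methoxy-3,6-dimethylbenzoyl)oxy]-2-hydroxy-3,5,6-trimethylbenzoate | COC(=O)c1c(C)c(C)c(OC(=O)c2c(C)c(Cl)c(OC)c(C)c2O)c(C)c1O | target

## Step count and least certain steps

Total step count: 9. Longest linear sequence: 6 steps (steps 1, 2, 3, 4, 8 and 9, from 1 to 15); the ring A branch (steps 5, 6, 7) joins at step 8.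

Step 8 (key step).
- Risk: slow or unselective ligand coupling. The iodine of 12 is surrounded by four ortho substituents, which may retard binding of the hindered carboxylate or divert the coupling toward transfer of the trimethoxyphenyl group. At the temperature required, the carboxylate may instead dealkylate a methoxyl or ester methyl of the cationic ring.
- Fallback: acylation through an acylium ion, setting out from 4 and 11 and returning at 13. Iodine–magnesium exchange on 4 with iPrMgCl·LiCl (THF, −20 °C) would give [3-methoxy-4-(methoxycarbonyl)-2,5,6-trimethylphenyl]magnesium chloride F1. B(OMe)3 would trap it as methyl 4-(dimethoxyboranyl)-2-methoxy-3,5,6-trimethylbenzoate F2. H2O2/NaOH at 0 °C would oxidise this to the phenol methyl 4-hydroxy-2-methoxy-3,5,6-trimethylbenzoate F3. Acid 11 and F3 with (CF3CO)2O in toluene at rt would pass through the mixed anhydride 5-chloro-2,4-dimethoxy-3,6-dimethylbenzoic trifluoroacetic anhydride F4. Its ionisation to a linear, donor-stabilised aroyl cation avoids the tetrahedral intermediate, and acylation of F3 would give 13.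

Step 9.
- Risk: loss of discrimination between chelated and unchelated methoxyls. The ring A C4 methoxyl is twisted out of the ring plane by its methyl and chlorine neighbours and is therefore more basic than an ordinary anisole oxygen. Dealkylation of the hindered methyl ester by the Lewis acid is a second possibility.
- Fallback: exhaustive demethylation and selective re-methylation, from 13 back to 15. BBr3 (excess, CH2Cl2, −78 °C to rt) would cleave all three aryl methyl ethers to the triphenol methyl 4-[(5-chloro-2,4-dihydroxy-3,6-dimethylbenzoyl)oxy]-2-hydroxy-3,5,6-trimethylbenzoate F5. MeI with KHCO3 in DMF at rt would then alkylate only the acidic, non-chelated ring A C4 hydroxyl (and any carboxyl set free), since the two chelated hydroxyls are not deprotonated by hydrogen carbonate. This would give 15.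

Step 3.
- Risk: incomplete substitution or reversal by protodeiodination. The position is para to an ester and squeezed between two methyl groups, and crowded aryl iodides can lose iodine again in strong acid.
- Fallback: bromination and halogen exchange, from 3 back to 4. The smaller, less reversible electrophile Br2 (AcOH, dark, rt) would give methyl 4-bromo-2-methoxy-3,5,6-trimethylbenzoate F6. Copper-catalysed aromatic Finkelstein exchange (CuI cat., N,N'-dimethylethylenediamine, NaI, 1,4-dioxane, 110 °C) would convert it into 4.

Step 1.
- Risk: low conversion or thermal reversal of the carboxylation, because the entering carboxyl is buttressed by the adjacent methyl group.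
- Fallback: formylation and oxidation, from 1 back to 2. Magnesium-mediated ortho-formylation (MgCl2, Et3N, paraformaldehyde, MeCN, reflux) would give 2-hydroxy-3,5,6-trimethylbenzaldehyde F7. Pinnick oxidation (NaClO2, NaH2PO4, 2-methyl-2-butene, tBuOH/H2O) would give 2.

Step 7.
- Risk: sluggish acyl substitution at the doubly ortho-substituted ester, with ether cleavage if the conditions are forced.
- Fallback: a switch from acyl–oxygen to alkyl–oxygen cleavage, from 10 back to 11. LiI in refluxing EtOAc would demethylate the ester by SN2 attack of iodide on the ester methyl group, which is indifferent to crowding at the carbonyl carbon. Acidification would give 11. No new compound is involved.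

## Further compounds

F1 | step 8 | [3-methoxy-4-(methoxycarbonyl)-2,5,6-trimethylphenyl]magnesium chloride | COC(=O)c1c(C)c(C)c([Mg]Cl)c(C)c1OC
F2 | step 8 | methyl 4-(dimethoxyboranyl)-2-methoxy-3,5,6-trimethylbenzoate | COC(=O)c1c(C)c(C)c(B(OC)OC)c(C)c1OC
F3 | step 8 | methyl 4-hydroxy-2-methoxy-3,5,6-trimethylbenzoate | COC(=O)c1c(C)c(C)c(O)c(C)c1OC
F4 | step 8 | 5-chloro-2,4-dimethoxy-3,6-dimethylbenzoic trifluoroacetic anhydride | COc1c(C)c(OC)c(Cl)c(C)c1C(=O)OC(=O)C(F)(F)F
F5 | step 9 | methyl 4-[(5-chloro-2,4-dihydroxy-3,6-dimethylbenzoyl)oxy]-2-hydroxy-3,5,6-trimethylbenzoate | COC(=O)c1c(C)c(C)c(OC(=O)c2c(C)c(Cl)c(O)c(C)c2O)c(C)c1O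
F6 | step 3 | methyl 4-bromo-2-methoxy-3,5,6-trimethylbenzoate | COC(=O)c1c(C)c(C)c(Br)c(C)c1OC
F7 | step 1 | 2-hydroxy-3,5,6-trimethylbenzaldehyde | O=Cc1c(C)c(C)cc(C)c1O
F0 | step 7 | none | none
A1 | alternative 1 | methyl 3-oxopentanoate | CCC(=O)CC(=O)OC
A2 | alternative 1 | methyl tiglate (methyl (E)-2-methylbut-2-enoate) | C/C=C(\C)C(=O)OC
A3 | alternative 1 | methyl 3,5,6-trimethyl-2,4-dioxocyclohexane-1-carboxylate (diastereomer mixture) | COC(=O)C1C(C)C(C)C(=O)C(C)C1=O
A4 | alternative 1 | methyl 2,4-dihydroxy-3,5,6-trimethylbenzoate | COC(=O)c1c(C)c(C)c(O)c(C)c1O
A5 | alternative 2 | methyl (E)-5-diazo-3-methyl-4-oxohex-2-enoate | COC(=O)/C=C(\C)C(=O)C(C)=[N+]=[N-]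
A6 | alternative 2 | 1-(triisopropylsiloxy)propyne | CC#CO[Si](C(C)C)(C(C)C)C(C)C
A7 | alternative 2 | methyl 2-hydroxy-3,5,6-trimethyl-4-(triisopropylsilyloxy)benzoate | COC(=O)c1c(C)c(C)c(O[Si](C(C)C)(C(C)C)C(C)C)c(C)c1O
A8 | alternative 3 | 1,3-dimethoxy-2-methyl-1-(trimethylsilyloxy)buta-1,3-diene | C=C(OC)C(C)=C(OC)O[Si](C)(C)C
A9 | alternative 3 | methyl 4-(but-2-ynoyloxy)-2-(methoxymethoxy)-3,5,6-trimethylbenzoate | COCOc1c(C)c(OC(=O)C#CC)c(C)c(C)c1C(=O)OC
A10 | alternative 3 | methyl 4-[(2-hydroxy-4-methoxy-3,6-dimethylbenzoyl)oxy]-2-(methoxymethoxy)-3,5,6-trimethylbenzoate | COCOc1c(C)c(OC(=O)c2c(C)cc(OC)c(C)c2O)c(C)c(C)c1C(=O)OC
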